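## Retrosynthetic overview

1. Side lactone (ring E) last: the C18–C19 bond comes from a chiral zinc homoenolate adding to a C3 aldehyde placed by formylation of the tetracyclic pyrrole.
2. Carbocycle (ring B) by intramolecular Friedel–Crafts/Michael closure C1–C12 of the pyrrole onto a butenolide; the fused lactone (ring D) comes from 2-(ethoxycarbonyl)allylation of a C11 aldehyde.
3. Pyrrole (ring A) and azepine (ring C) are made together by Paal–Knorr condensation of an ε-amino 1,4-keto-aldehyde. Its key C9a–C1 bond is made by a nitromethyl carbon acting as an acyl-anion equivalent (nitronate + acrolein, then Nef).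
4. C9 and C10 are set by an organocatalytic Michael addition of butanal to a nitroalkene made from 6-bromohex-1-ene.
5. Ring order: D (step 4), then A + C (step 6), then B (step 7), then E (step 9).

Assumption: locants C1–C22 in names and comments follow tuberostemonine numbering (pyrrole C1, C2, C3, N4, C9a; azepine C5–C9; ring B C9, C10, C11, C12, C1, C9a; fused lactone O–C11, C12, C13, C14, methyl C15; ethyl C16–C17 on C10; side lactone C18–C21, methyl C22). The target is then 9R,10R,11S,12R,13R,18S,20S, with H-11, H-12 and H-13 all cis. The route is a proposal and has not been run.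

## Route

Step 1
Reactants: 1 6-bromohex-1-ene; 2 di-tert-butyl iminodicarboxylate
Product: 3 di-tert-butyl (hex-5-en-1-yl)imidodicarbonate
Conditions: Cs2CO3, NaI (cat.), DMF, 60 °C
Reagents that add atoms: di-tert-butyl iminodicarboxylate (2), CC(C)(C)OC(=O)NC(=O)OC(C)(C)C
Why: SN2 N-alkylation of the acidic imidodicarbonate gives a nitrogen without N–H, so it cannot add to the nitroalkene made next.

Step 2
Reactants: 3 di-tert-butyl (hex-5-en-1-yl)imidodicarbonate
Product: 4 di-tert-butyl [(5E)-6-nitrohex-5-en-1-yl]imidodicarbonate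
Conditions: AgNO2 (3 equiv), TEMPO (0.4 equiv), 4 Å MS, ClCH2CH2Cl, 70 °C
Reagents that add atoms: AgNO2 (silver nitrite), [Ag+].[O-]N=O
Why: Radical nitration–dehydrogenation of a terminal alkene (NO2 radical addition, TEMPO-mediated hydrogen abstraction) gives the E-nitroalkene selectively.

Step 3
Reactants: 4 di-tert-butyl [(5E)-6-nitrohex-5-en-1-yl]imidodicarbonate; 5 butanal
Product: 6 di-tert-butyl [(5R,6R)-6-formyl-5-(nitromethyl)octyl]imidodicarbonate
Conditions: (S)-2-[diphenyl(trimethylsilyloxy)methyl]pyrrolidine (10 mol%), 4-nitrophenol (10 mol%), 5 (3 equiv), toluene, 0 °C to rt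
Reagents that add atoms: butanal (5), CCCC=O
Why: Hayashi–Jørgensen enamine Michael addition; the shielded E-enamine adds to the E-nitroalkene through the synclinal transition state to give the syn adduct, setting C10 (R) and C9 (R) under catalyst control.

Step 4
Reactants: 6 di-tert-butyl [(5R,6R)-6-formyl-5-(nitromethyl)octyl]imidodicarbonate; 7 ethyl 2-(bromomethyl)prop-2-enoate
Product: 9 di-tert-butyl {(5R,6R)-6-[(2R)-4-methylidene-5-oxooxolan-2-yl]-5-(nitromethyl)octyl}imidodicarbonate, via hydroxy ester 8 (not isolated)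
Conditions: indium powder (1.5 equiv), THF/H2O 1:1, rt; then TsOH·H2O (10 mol%), CH2Cl2, rt
Reagents that add atoms: ethyl 2-(bromomethyl)prop-2-enoate (7), C=C(CBr)C(=O)OCC
Why: Barbier 2-(ethoxycarbonyl)allylation under Felkin–Anh control (attack anti to the branched C9 substituent, ethyl as the medium group) sets C11 with the ethyl/oxygen relationship of the target (about 4:1 expected, minor epimer removed here), and acid closes the α-methylidene lactone; aliphatic nitro and carbamate groups tolerate aqueous indium.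

Step 5 (key C–C bond)
Reactants: 9 di-tert-butyl {(5R,6R)-6-[(2R)-4-methylidene-5-oxooxolan-2-yl]-5-(nitromethyl)octyl}imidodicarbonate; 10 prop-2-enal
Product: 11 di-tert-butyl {(5R,6R)-6-[(2R)-4-methylidene-5-oxooxolan-2-yl]-5-(1-nitro-4-oxobutyl)octyl}imidodicarbonate (both epimers at the nitro carbon)
Conditions: 10 (1.2 equiv), Et3N (20 mol%), CH2Cl2, 0 °C
Reagents that add atoms: prop-2-enal (10), C=CC=O
Why: Nitro-Michael addition in which the nitronate carbon serves as an acyl-anion equivalent for C9a (unmasked by the Nef reaction in step 6), joining the future carbonyl carbon C9a to the β-carbon C1 of acrolein; the new nitro-bearing stereocenter is destroyed later and the exocyclic methylidene lactone is too far for a competing cyclization.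

Step 6
Reactants: 11 di-tert-butyl {(5R,6R)-6-[(2R)-4-methylidene-5-oxooxolan-2-yl]-5-(1-nitro-4-oxobutyl)octyl}imidodicarbonate
Product: 14 (5R)-3-methylidene-5-{(1R)-1-[(9R)-6,7,8,9-tetrahydro-5H-pyrrolo[1,2-a]azepin-9-yl]propyl}oxolan-2-one, via amine salt 12 (not isolated), via amino ketoaldehyde 13 (not isolated)
Conditions: CF3CO2H, CH2Cl2, 0 °C; evaporate; aq. TiCl3 (8 equiv), THF, rt; then NaOAc to pH 5, 0.01 M, 45 °C
Reagents that add atoms: none
Why: Acid removes both Boc groups, TiCl3 effects a McMurry-type reductive Nef reaction that turns the nitro carbon into the C9a ketone, and on buffering the ε-amino 1,4-keto-aldehyde undergoes intramolecular Paal–Knorr condensation to form pyrrole and azepine together; no stereocenter is created and C9 survives if the ketone is consumed quickly.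

Step 7
Reactants: 14 (5R)-3-methylidene-5-{(1R)-1-[(9R)-6,7,8,9-tetrahydro-5H-pyrrolo[1,2-a]azepin-9-yl]propyl}oxolan-2-one
Product: 16 tetracyclic pyrrole lactone (9R,10R,11S,12R,13R; H at C3), via butenolide 15 (not isolated)
Conditions: RhH(CO)(PPh3)3 (5 mol%), toluene, 90 °C; then Sc(OTf)3 (10 mol%), (CF3)2CHOH, 0.01 M, 0 °C to rt
Reagents that add atoms: none
Why: Rhodium hydride isomerization moves the exocyclic alkene into conjugation, then intramolecular Friedel–Crafts/Michael addition of pyrrole C1 to C12 closes ring B; the tether forces the cis ring fusion (C12) and the lactone enol is protonated from the convex face in the protic solvent, giving 13R (H-12/H-13 cis).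

Step 8
Reactants: 16 tetracyclic pyrrole lactone (9R,10R,11S,12R,13R; H at C3)
Product: 17 3-formyl tetracyclic pyrrole lactone (9R,10R,11S,12R,13R)
Conditions: POCl3, DMF, 0 °C to rt; aq. NaOAc
Reagents that add atoms: N,N-dimethylformamide, CN(C)C=O; water, O
Why: Vilsmeier–Haack formylation at the only free pyrrole α-position; the mild buffered work-up leaves the kinetically set C13 untouched.

Step 9
Reactants: 17 3-formyl tetracyclic pyrrole lactone (9R,10R,11S,12R,13R); 18 methyl (2R)-3-iodo-2-methylpropanoate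
Product: 21 target CNP0232452.6 (9R,10R,11S,12R,13R,18S,20S), via diorganozinc 19 (not isolated), via hydroxy ester zinc alkoxide 20 (not isolated)
Conditions: 18 (5 equiv), Et2Zn, CuI (cat.), 50 °C, then vacuum; Ti(OiPr)4 (2 equiv), (1R,2R)-1,2-bis(trifluoromethanesulfonamido)cyclohexane (10 mol%), toluene, −20 °C to rt; aq. NH4Cl
Reagents that add atoms: methyl (2R)-3-iodo-2-methylpropanoate (18), IC[C@H](C)C(=O)OC
Why: Iodine–zinc exchange gives a zinc homoenolate that adds to the aldehyde Si face under titanium bis(sulfonamide) catalysis (the sense that gives (S)-carbinols from aryl aldehydes), setting C18 (S); C20 (S) is carried in from the reagent, and the alkoxide closes the cis lactone on the methyl ester on warming.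

## Compound list

1 | 6-bromohex-1-ene | C=CCCCCBr | starting material
2 | di-tert-butyl iminodicarboxylate | CC(C)(C)OC(=O)NC(=O)OC(C)(C)C | starting material
3 | di-tert-butyl (hex-5-en-1-yl)imidodicarbonate | C=CCCCCN(C(=O)OC(C)(C)C)C(=O)OC(C)(C)C | intermediate
4 | di-tert-butyl [(5E)-6-nitrohex-5-en-1-yl]imidodicarbonate | [O-][N+](=O)/C=C/CCCCN(C(=O)OC(C)(C)C)C(=O)OC(C)(C)C | intermediate
5 | butanal | CCCC=O | starting material
6 | di-tert-butyl [(5R,6R)-6-formyl-5-(nitromethyl)octyl]imidodicarbonate | CC[C@H]([C@H](C[N+](=O)[O-])CCCCN(C(=O)OC(C)(C)C)C(=O)OC(C)(C)C)C=O | intermediate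
7 | ethyl 2-(bromomethyl)prop-2-enoate | C=C(CBr)C(=O)OCC | starting material
8 | ethyl (4R,5R,6R)-10-[bis(tert-butoxycarbonyl)amino]-5-ethyl-4-hydroxy-2-methylidene-6-(nitromethyl)decanoate | CC[C@H]([C@H](C[N+](=O)[O-])CCCCN(C(=O)OC(C)(C)C)C(=O)OC(C)(C)C)[C@H](O)CC(=C)C(=O)OCC | intermediate
9 | di-tert-butyl {(5R,6R)-6-[(2R)-4-methylidene-5-oxooxolan-2-yl]-5-(nitromethyl)octyl}imidodicarbonate | CC[C@H]([C@H](C[N+](=O)[O-])CCCCN(C(=O)OC(C)(C)C)C(=O)OC(C)(C)C)[C@@H]1OC(=O)C(=C)C1 | intermediate
10 | prop-2-enal (acrolein) | C=CC=O | starting material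
11 | di-tert-butyl {(5R,6R)-6-[(2R)-4-methylidene-5-oxooxolan-2-yl]-5-(1-nitro-4-oxobutyl)octyl}imidodicarbonate, both epimers at the nitro carbon (that center left undefined in the SMILES) | CC[C@H]([C@H](C(CCC=O)[N+](=O)[O-])CCCCN(C(=O)OC(C)(C)C)C(=O)OC(C)(C)C)[C@@H]1OC(=O)C(=C)C1 | intermediate
12 | (5R)-5-[(3R,4R)-8-amino-4-(1-nitro-4-oxobutyl)octan-3-yl]-3-methylideneoxolan-2-one, present as its trifluoroacetate | CC[C@H]([C@H](C(CCC=O)[N+](=O)[O-])CCCCN)[C@@H]1OC(=O)C(=C)C1 | intermediate
13 | (5R)-5-[(3R,4R)-8-amino-4-(4-oxobutanoyl)octan-3-yl]-3-methylideneoxolan-2-one | CC[C@H]([C@H](C(=O)CCC=O)CCCCN)[C@@H]1OC(=O)C(=C)C1 | intermediate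
14 | (5R)-3-methylidene-5-{(1R)-1-[(9R)-6,7,8,9-tetrahydro-5H-pyrrolo[1,2-a]azepin-9-yl]propyl}oxolan-2-one | CC[C@H]([C@H]1CCCCn2cccc12)[C@@H]1OC(=O)C(=C)C1 | intermediate
15 | (5S)-3-methyl-5-{(1R)-1-[(9R)-6,7,8,9-tetrahydro-5H-pyrrolo[1,2-a]azepin-9-yl]propyl}furan-2(5H)-one | CC[C@H]([C@H]1CCCCn2cccc12)[C@@H]1OC(=O)C(C)=C1 | intermediate
16 | tetracyclic pyrrole lactone: the target without its side lactone, H at C3; 9R,10R,11S,12R,13R | CC[C@H]1[C@@H]2OC(=O)[C@H](C)[C@@H]2c2ccn3c2[C@@H]1CCCC3 | intermediate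
17 | 3-formyl derivative of 16; 9R,10R,11S,12R,13R | CC[C@H]1[C@@H]2OC(=O)[C@H](C)[C@@H]2c2cc(C=O)n3c2[C@@H]1CCCC3 | intermediate
18 | methyl (2R)-3-iodo-2-methylpropanoate | IC[C@H](C)C(=O)OC | starting material
19 | bis[(2R)-3-methoxy-2-methyl-3-oxopropyl]zinc | COC(=O)[C@@H](C)C[Zn]C[C@H](C)C(=O)OC | intermediate
20 | methyl (2S,4S)-4-hydroxy-2-methyl-4-(tetracycl-3-yl)butanoate, present as its zinc alkoxide; ring stereocenters as in 16 | CC[C@H]1[C@@H]2OC(=O)[C@H](C)[C@@H]2c2cc([C@@H](O)C[C@H](C)C(=O)OC)n3c2[C@@H]1CCCC3 | intermediate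
21 | target CNP0232452.6; 9R,10R,11S,12R,13R,18S,20S | CC[C@H]1[C@@H]2OC(=O)[C@H](C)[C@@H]2c2cc([C@@H]3C[C@H](C)C(=O)O3)n3c2[C@@H]1CCCC3 | target

## Summary

Total step count: 9. Longest linear sequence: 9 steps (1 to 21).

Three steps most likely to fail:

Step 6. Deprotection, Nef reaction and Paal–Knorr closure are run in one pot on a substrate that carries an α-methylidene lactone. The free keto-aldehyde can epimerize at C9, form a furan, or the amine can add to the methylidene lactone. The fallback sets out from 11 and separates carbonyl unmasking from ring closure with an oxidative instead of a reductive Nef reaction. Brief nitronate formation (DBU, CH2Cl2/MeOH, −20 °C) followed by KHSO5 in phosphate buffer gives the isolated di-tert-butyl {(5R,6R)-6-[(2R)-4-methylidene-5-oxooxolan-2-yl]-5-(4-oxobutanoyl)octyl}imidodicarbonate F1. This is purified, deprotected with CF3CO2H and cyclized in dilute NaOAc/AcOH, coming back to the route at 14.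

Step 7. The pyrrole in 14 has a free, very nucleophilic α-position (C3). It can attack the butenolide of a second molecule or decompose under acid before the six-membered ring closes. The fallback sets out from 14 and blocks and deactivates C3 first. Vilsmeier–Haack formylation (POCl3, DMF) gives (9R)-9-{(1R)-1-[(2R)-4-methylidene-5-oxooxolan-2-yl]propyl}-6,7,8,9-tetrahydro-5H-pyrrolo[1,2-a]azepine-3-carbaldehyde F2. RhH(CO)(PPh3)3 isomerization gives (9R)-9-{(1R)-1-[(2S)-4-methyl-5-oxo-2,5-dihydrofuran-2-yl]propyl}-6,7,8,9-tetrahydro-5H-pyrrolo[1,2-a]azepine-3-carbaldehyde F3. The acylpyrrole, which reacts preferentially at the required carbon, is then cyclized with CF3SO3H in (CF3)2CHOH, coming back to the route at 17.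

Step 9. The pyrrole aldehyde is a weak electrophile and a β-ester diorganozinc is a sluggish, internally chelated nucleophile, so conversion or the C18 selectivity may be poor. The fallback sets out from 17 and builds the lactone by catalyst-controlled allylation and hydrogenation instead. Iridium-catalysed 2-(alkoxycarbonyl)allylation with the tert-butyl carbonate of methyl 2-(hydroxymethyl)acrylate is used ([Ir(cod)Cl]2, SEGPHOS enantiomer chosen for the 18S carbinol, 4-cyano-3-nitrobenzoic acid, Cs2CO3, 2-propanol, THF). It gives methyl (4S)-4-hydroxy-2-methylidene-4-(tetracycl-3-yl)butanoate F4, which lactonizes in the flask to (5S)-3-methylidene-5-(tetracycl-3-yl)oxolan-2-one F5. Hydrogenation with RhCl(PPh3)3 (H2, 1 atm, benzene) adds hydrogen anti to the pyrrolyl group and gives the cis 20S methyl lactone, coming back to the route at 21.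

Further compounds
F1 | step 6 | di-tert-butyl {(5R,6R)-6-[(2R)-4-methylidene-5-oxooxolan-2-yl]-5-(4-oxobutanoyl)octyl}imidodicarbonate | CC[C@H]([C@H](C(=O)CCC=O)CCCCN(C(=O)OC(C)(C)C)C(=O)OC(C)(C)C)[C@@H]1OC(=O)C(=C)C1
F2 | step 7 | (9R)-9-{(1R)-1-[(2R)-4-methylidene-5-oxooxolan-2-yl]propyl}-6,7,8,9-tetrahydro-5H-pyrrolo[1,2-a]azepine-3-carbaldehyde | CC[C@H]([C@H]1CCCCn2c(C=O)ccc12)[C@@H]1OC(=O)C(=C)C1
F3 | step 7 | (9R)-9-{(1R)-1-[(2S)-4-methyl-5-oxo-2,5-dihydrofuran-2-yl]propyl}-6,7,8,9-tetrahydro-5H-pyrrolo[1,2-a]azepine-3-carbaldehyde | CC[C@H]([C@H]1CCCCn2c(C=O)ccc12)[C@@H]1OC(=O)C(C)=C1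
F4 | step 9 | methyl (4S)-4-hydroxy-2-methylidene-4-(tetracycl-3-yl)butanoate, ring stereocenters as in 16 | CC[C@H]1[C@@H]2OC(=O)[C@H](C)[C@@H]2c2cc([C@@H](O)CC(=C)C(=O)OC)n3c2[C@@H]1CCCC3
F5 | step 9 | (5S)-3-methylidene-5-(tetracycl-3-yl)oxolan-2-one, ring stereocenters as in 16 | CC[C@H]1[C@@H]2OC(=O)[C@H](C)[C@@H]2c2cc([C@@H]3CC(=C)C(=O)O3)n3c2[C@@H]1CCCC3
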